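**Retrosynthetic overview**
1. Target ⇒ 3α-hydroxy-15-aldehyde (acetylation last) ⇒ 3α,15-diol (primary-selective oxidation) ⇒ 3-ketone (catalyst-controlled reduction, which also turns the two decalin-antipodal cyclisation products into a separable axial/equatorial pair).
2. Key disconnection C4–C5 (then C9–C10): the 3-oxo-19-ester decalin ⇒ an acyclic α-methyl β-keto ester. Mn(OAc)3 turns the enolate carbon C4 into an electrophilic α-keto radical (enolonium-type reactivity) that attacks the nucleophilic C5=C10 alkene.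
3. Ring order: the oxirane first, then ring A (C4–C5) and ring B (C10–C9) in one cascade, ended by Cu(OAc)2 as the 8(17)-alkene. The oxirane also keeps the third alkene out of the cascade.
4. β-Keto ester ⇒ γ-alkylation of the dianion of methyl 2-methylacetoacetate with an (E)-allylic chloride.
5. Chloride ⇒ (2E,6E)-farnesol by Sharpless epoxidation (sets C13/C14), terminal SeO2 oxidation and allylic-selective chlorination; no protecting groups.

Assumption: labdane numbering (C1–C20; the ester carbon C19 is the β, axial substituent on C4) is used for all cyclised compounds, and farnesol, methyl 2-methylacetoacetate and D-(−)-diethyl tartrate are bought.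

**Step 1**
Reactants: 1 (2E,6E)-farnesol
Product: 2 [(2R,3R)-3-[(3E)-4,8-dimethylnona-3,7-dien-1-yl]-3-methyloxiran-2-yl]methanol
Conditions: Ti(OiPr)4 (10 mol%), D-(−)-diethyl tartrate (12 mol%), t-BuOOH (2 equiv, isooctane), 4 Å MS, CH2Cl2, −20 °C
Reagents that add atoms: tert-butyl hydroperoxide, CC(C)(C)OO
Why: Katsuki–Sharpless asymmetric epoxidation: the allylic hydroxyl binds the titanium tartrate peroxide complex so only the 2,3-alkene reacts, and D-(−)-tartrate gives the (2R,3R) epoxide (antipode of the (2S,3S) epoxide from L-(+)-tartrate), which fixes C13 and C14 of the target.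

**Step 2**
Reactants: 2 [(2R,3R)-3-[(3E)-4,8-dimethylnona-3,7-dien-1-yl]-3-methyloxiran-2-yl]methanol
Product: 3 (2E,6E)-9-[(2R,3R)-3-(hydroxymethyl)-2-methyloxiran-2-yl]-2,6-dimethylnona-2,6-dien-1-ol
Conditions: SeO2 (0.4 equiv), t-BuOOH (3 equiv), salicylic acid (0.1 equiv), CH2Cl2, 0 °C → 20 °C
Reagents that add atoms: selenium dioxide, O=[Se]=O (oxygen carrier); tert-butyl hydroperoxide, CC(C)(C)OO (terminal oxygen source)
Why: Selenium dioxide allylic oxidation (ene reaction then [2,3]-sigmatropic shift) attacks the most electron-rich, least hindered terminal trisubstituted alkene at its (E)-methyl group and returns the (E)-allylic alcohol; the epoxy alcohol end is inert and no stereocentre is formed.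

**Step 3**
Reactants: 3 (2E,6E)-9-[(2R,3R)-3-(hydroxymethyl)-2-methyloxiran-2-yl]-2,6-dimethylnona-2,6-dien-1-ol
Product: 5 [(2R,3R)-3-[(3E,7E)-9-chloro-4,8-dimethylnona-3,7-dien-1-yl]-3-methyloxiran-2-yl]methanol, via allyloxysulfonium chloride 4 (not isolated)
Conditions: NCS (1.15 equiv), Me2S (1.3 equiv), CH2Cl2, −40 °C → 0 °C
Reagents that add atoms: N-chlorosuccinimide, O=C1CCC(=O)N1Cl
Why: Corey–Kim chlorination: both hydroxyls can form oxysulfonium salts but only the allylic one (4) is displaced by chloride (SN2 at the primary carbon, alkene geometry kept), the saturated one returning the alcohol on work-up; no stereocentre is touched.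

**Step 4**
Reactants: 5 [(2R,3R)-3-[(3E,7E)-9-chloro-4,8-dimethylnona-3,7-dien-1-yl]-3-methyloxiran-2-yl]methanol; 6 methyl 2-methylacetoacetate (methyl 2-methyl-3-oxobutanoate)
Product: 8 methyl (6E,10E)-13-[(2R,3R)-3-(hydroxymethyl)-2-methyloxiran-2-yl]-2,6,10-trimethyl-3-oxotrideca-6,10-dienoate (both C2 epimers), via acetoacetate dianion 7 (not isolated)
Conditions: 6 (2.4 equiv), NaH (2.4 equiv), THF, 0 °C; n-BuLi (2.4 equiv), 0 °C; then 5, 0 °C; aq NH4Cl
Reagents that add atoms: none
Why: Weiler dianion alkylation: one equivalent of dianion is spent on the free hydroxyl and the terminal (γ) carbanion of 7 displaces the primary allylic chloride by SN2 without opening the trisubstituted epoxide at 0 °C; the α-stereocentre is left unset because step 5 planarises it.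

**Step 5**
Reactants: 8 methyl (6E,10E)-13-[(2R,3R)-3-(hydroxymethyl)-2-methyloxiran-2-yl]-2,6,10-trimethyl-3-oxotrideca-6,10-dienoate
Product: 12 methyl (4R,5R,9S,10R,13R,14R)-13,14-epoxy-15-hydroxy-3-oxolabd-8(17)-en-19-oate, via acyclic C4 radical 9 (not isolated), via monocyclic C10 radical 10 (not isolated), via bicyclic C8 radical 11 (not isolated)
Conditions: Mn(OAc)3·2H2O (2.2 equiv), Cu(OAc)2·H2O (1.0 equiv), KOAc (2 equiv), degassed AcOH–EtOH 1:4 (0.03 M), 20 °C; the bicyclic keto ester fraction is collected by chromatography and used as obtained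
Reagents that add atoms: none
Why: Mn(OAc)3/Cu(OAc)2 oxidative free-radical polyene cyclisation (Snider type): trivalent manganese oxidises the β-keto ester enol so that the donor carbon C4 becomes the electrophilic α-keto radical 9, which bonds to the nucleophilic alkene carbon C5; two 6-endo closures through a chair–chair array of the (E,E)-diene give the trans-decalin with H5 α, C10-methyl β, the C9 side chain equatorial (β) and the ester axial (cis to the C10 methyl, the established outcome for α-methyl β-keto esters), and divalent copper oxidises the tertiary radical 11 with loss of a C17 hydrogen to the exocyclic 8(17)-alkene; because the remote epoxide cannot bias the folding, 12 is obtained as a 1:1 mixture with its decalin-antipodal (4S,5S,9R,10S,13R,14R) diastereomer, which does not separate at this stage and is removed in step 6.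

**Step 6**
Reactants: 12 methyl (4R,5R,9S,10R,13R,14R)-13,14-epoxy-15-hydroxy-3-oxolabd-8(17)-en-19-oate (used as the 1:1 mixture with its decalin-antipodal diastereomer from step 5)
Product: 13 methyl (3R,4R,5R,9S,10R,13R,14R)-13,14-epoxy-3α,15-dihydroxylabd-8(17)-en-19-oate
Conditions: (S)-Me-CBS oxazaborolidine [(S)-1-methyl-3,3-diphenyltetrahydro-1H,3H-pyrrolo[1,2-c][1,3,2]oxazaborole] (0.3 equiv), catecholborane (3 equiv), toluene, −40 °C → 0 °C; MeOH, aq Na2CO3; silica gel chromatography
Reagents that add atoms: none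
Why: Corey–Bakshi–Shibata reduction under catalyst control: the oxazaborolidine binds the carbonyl lone pair anti to the quaternary C4 and delivers hydride to the same prochiral face of both decalin series (3R carbinol, as for the large/small model with C4 large), which in 12 gives the axial 3α-alcohol 13 and in the co-formed diastereomer gives the equatorial alcohol, so the two remote diastereomers become an axial/equatorial pair that separates on silica and only 13 is kept; catecholborane neither hydroborates the 8(17)-alkene nor opens the epoxide at this temperature.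

**Step 7**
Reactants: 13 methyl (3R,4R,5R,9S,10R,13R,14R)-13,14-epoxy-3α,15-dihydroxylabd-8(17)-en-19-oate
Product: 14 methyl (3R,4R,5R,9S,10R,13R,14S)-13,14-epoxy-3α-hydroxy-15-oxolabd-8(17)-en-19-oate
Conditions: 2,2,6,6-tetramethylpiperidin-1-oxyl (TEMPO, 0.2 equiv), PhI(OAc)2 (1.2 equiv), CH2Cl2, 20 °C
Reagents that add atoms: none
Why: Oxoammonium (TEMPO/PhI(OAc)2) oxidation takes the primary alcohol and leaves the hindered axial 3α-hydroxyl, and the epoxy aldehyde cannot epimerise because enolisation would place a double bond on the oxirane; C14 changes from R to S by priority only.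

**Step 8**
Reactants: 14 methyl (3R,4R,5R,9S,10R,13R,14S)-13,14-epoxy-3α-hydroxy-15-oxolabd-8(17)-en-19-oate
Product: 15 methyl (3R,4R,5R,9S,10R,13R,14S)-3α-acetoxy-13,14-epoxy-15-oxolabd-8(17)-en-19-oate (CNP0145900.1)
Conditions: Ac2O (5 equiv), 4-(dimethylamino)pyridine (0.3 equiv), pyridine, CH2Cl2, 0 °C → 20 °C
Reagents that add atoms: acetic anhydride, CC(=O)OC(C)=O
Why: Nucleophilic-catalysed (4-(dimethylamino)pyridine) acylation of the axial 3α-hydroxyl with retention at C3; the non-enolisable epoxy aldehyde has no group that acetic anhydride acylates under base.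

**Compound list**
1 | (2E,6E)-farnesol | CC(C)=CCC/C(C)=C/CC/C(C)=C/CO | starting material
2 | [(2R,3R)-3-[(3E)-4,8-dimethylnona-3,7-dien-1-yl]-3-methyloxiran-2-yl]methanol | CC(C)=CCC/C(C)=C/CC[C@@]1(C)O[C@@H]1CO | intermediate
3 | (2E,6E)-9-[(2R,3R)-3-(hydroxymethyl)-2-methyloxiran-2-yl]-2,6-dimethylnona-2,6-dien-1-ol | OC/C(C)=C/CC/C(C)=C/CC[C@@]1(C)O[C@@H]1CO | intermediate
4 | dimethyl(allyloxy)sulfonium chloride of 3 (allylic oxygen on sulfur; not isolated) | C[S+](C)OC/C(C)=C/CC/C(C)=C/CC[C@@]1(C)O[C@@H]1CO.[Cl-] | intermediate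
5 | [(2R,3R)-3-[(3E,7E)-9-chloro-4,8-dimethylnona-3,7-dien-1-yl]-3-methyloxiran-2-yl]methanol | ClC/C(C)=C/CC/C(C)=C/CC[C@@]1(C)O[C@@H]1CO | intermediate
6 | methyl 2-methylacetoacetate | COC(=O)C(C)C(C)=O | starting material
7 | sodium lithium dianion (1,3-dienolate) of 6 (not isolated) | C=C([O-])C(C)=C([O-])OC.[Na+].[Li+] | intermediate
8 | methyl (6E,10E)-13-[(2R,3R)-3-(hydroxymethyl)-2-methyloxiran-2-yl]-2,6,10-trimethyl-3-oxotrideca-6,10-dienoate (C2 epimers) | COC(=O)C(C)C(=O)CC/C(C)=C/CC/C(C)=C/CC[C@@]1(C)O[C@@H]1CO | intermediate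
9 | acyclic C4 (α-keto ester) radical of 8 (not isolated) | COC(=O)[C](C)C(=O)CC/C(C)=C/CC/C(C)=C/CC[C@@]1(C)O[C@@H]1CO | intermediate
10 | monocyclic C10 radical (ring A closed, 4R,5R; not isolated) | C/C(=C\CC[C@@]1(C)O[C@@H]1CO)CC[C@@H]2[C](C)CCC(=O)[C@]2(C)C(=O)OC | intermediate
11 | bicyclic C8 radical (rings A and B closed, 4R,5R,9S,10R; not isolated) | C[C]1CC[C@@H]2[C@](C)(CCC(=O)[C@]2(C)C(=O)OC)[C@H]1CC[C@@]1(C)O[C@@H]1CO | intermediate
12 | methyl (4R,5R,9S,10R,13R,14R)-13,14-epoxy-15-hydroxy-3-oxolabd-8(17)-en-19-oate (4β-CO2Me, 4α-Me, 5α-H, 9α-H, 10β-Me) | C=C1CC[C@@H]2[C@](C)(CCC(=O)[C@]2(C)C(=O)OC)[C@H]1CC[C@@]1(C)O[C@@H]1CO | intermediate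
13 | methyl (3R,4R,5R,9S,10R,13R,14R)-13,14-epoxy-3α,15-dihydroxylabd-8(17)-en-19-oate (axial 3-OH) | C=C1CC[C@@H]2[C@](C)(CC[C@@H](O)[C@]2(C)C(=O)OC)[C@H]1CC[C@@]1(C)O[C@@H]1CO | intermediate
14 | methyl (3R,4R,5R,9S,10R,13R,14S)-13,14-epoxy-3α-hydroxy-15-oxolabd-8(17)-en-19-oate | C=C1CC[C@@H]2[C@](C)(CC[C@@H](O)[C@]2(C)C(=O)OC)[C@H]1CC[C@@]1(C)O[C@@H]1C=O | intermediate
15 | methyl (3R,4R,5R,9S,10R,13R,14S)-3α-acetoxy-13,14-epoxy-15-oxolabd-8(17)-en-19-oate | C=C1CC[C@@H]2[C@](C)(CC[C@@H](OC(C)=O)[C@]2(C)C(=O)OC)[C@H]1CC[C@@]1(C)O[C@@H]1C=O | target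

**Totals**
Total step count: 8. Longest linear sequence: 8 steps (1 → 15); 6 enters at step 4.

**Three steps most likely to fail**

Step 5. The free epoxy alcohol may be opened by acetic acid or the metal acetates, and the copper oxidation may give some endocyclic alkene. At most half of the cyclised material is 12, because the decalin-antipodal diastereomer forms in equal amount. The fallback sets out from 8 and comes back at 12, replacing the oxidative cyclisation by a neutral group-transfer cyclisation. The sodium enolate of 8 (NaH, 2.1 equiv, THF, 0 °C) is selenenylated with PhSeCl (−78 °C) to methyl (6E,10E)-13-[(2R,3R)-3-(hydroxymethyl)-2-methyloxiran-2-yl]-2,6,10-trimethyl-3-oxo-2-(phenylselanyl)trideca-6,10-dienoate F1. Photolysis (sunlamp, benzene, 20 °C) breaks the weak C–Se bond to the same radical 9, which closes both rings and takes the phenylselanyl group back at C8. This gives methyl (13R,14R)-13,14-epoxy-15-hydroxy-3-oxo-8-(phenylselanyl)labdan-19-oate F2 (ring configuration of 12, C8 epimers) and methyl (13R,14R)-13,14-epoxy-15-hydroxy-3-oxo-8-(phenylselanyl)-ent-labdan-19-oate F3 (mirror-image decalin, C8 epimers). H2O2–pyridine (CH2Cl2, 0 °C) oxidises the selenides, and syn-elimination of the selenoxide toward the C17 methyl returns 12 from F2. From F3 it returns methyl (4S,5S,9R,10S,13R,14R)-13,14-epoxy-15-hydroxy-3-oxolabd-8(17)-en-19-oate F4, the same diastereomer that accompanies 12 in step 5. The mixture then enters step 6 unchanged.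

Step 6. For 12 the catalyst must deliver hydride to the face that the axial ester shields (mismatched case), so the 3α:3β ratio from 12 may be modest; the co-formed diastereomer is the matched case. The fallback sets out from 12 (as the step 5 mixture) and comes back at 13, using a kinetic resolution followed by a substrate-controlled reduction. The same oxazaborolidine is used with limiting catecholborane (1.6 equiv: 1.0 for the hydroxyls, 0.6 for the ketone), so that only the matched, decalin-antipodal diastereomer is reduced. It gives methyl (3R,4S,5S,9R,10S,13R,14R)-13,14-epoxy-3,15-dihydroxylabd-8(17)-en-19-oate F5 (equatorial 3-hydroxyl). Unreacted keto alcohol 12 is separated from this diol by chromatography and reduced with LiBH(s-Bu)3 (THF, −78 °C), whose equatorial attack gives the axial alcohol 13.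

Step 8. The hindered axial hydroxyl needs a long acylation in the presence of the sensitive epoxy aldehyde. The fallback sets out from 13 and comes back at 15, acetylating first and oxidising last. Ac2O, 4-(dimethylamino)pyridine and pyridine convert 13 into methyl (3R,4R,5R,9S,10R,13R,14R)-3α,15-diacetoxy-13,14-epoxylabd-8(17)-en-19-oate F6. K2CO3 in MeOH at 0 °C removes only the unhindered primary acetate to give methyl (3R,4R,5R,9S,10R,13R,14R)-3α-acetoxy-13,14-epoxy-15-hydroxylabd-8(17)-en-19-oate F7. Dess–Martin periodinane with NaHCO3 (CH2Cl2, 20 °C) then gives 15.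

**Further compounds**
F1 | step 5 | methyl (6E,10E)-13-[(2R,3R)-3-(hydroxymethyl)-2-methyloxiran-2-yl]-2,6,10-trimethyl-3-oxo-2-(phenylselanyl)trideca-6,10-dienoate | COC(=O)C(C)([Se]c1ccccc1)C(=O)CC/C(C)=C/CC/C(C)=C/CC[C@@]2(C)O[C@@H]2CO
F2 | step 5 | methyl (13R,14R)-13,14-epoxy-15-hydroxy-3-oxo-8-(phenylselanyl)labdan-19-oate (ring configuration of 12, C8 epimers) | CC1([Se]c3ccccc3)CC[C@@H]2[C@](C)(CCC(=O)[C@]2(C)C(=O)OC)[C@H]1CC[C@@]1(C)O[C@@H]1CO
F3 | step 5 | methyl (13R,14R)-13,14-epoxy-15-hydroxy-3-oxo-8-(phenylselanyl)-ent-labdan-19-oate (mirror-image decalin, C8 epimers) | CC1([Se]c3ccccc3)CC[C@H]2[C@@](C)(CCC(=O)[C@@]2(C)C(=O)OC)[C@@H]1CC[C@@]1(C)O[C@@H]1CO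
F4 | step 5 | methyl (4S,5S,9R,10S,13R,14R)-13,14-epoxy-15-hydroxy-3-oxolabd-8(17)-en-19-oate (decalin-antipodal diastereomer of 12) | C=C1CC[C@H]2[C@@](C)(CCC(=O)[C@@]2(C)C(=O)OC)[C@@H]1CC[C@@]1(C)O[C@@H]1CO
F5 | step 6 | methyl (3R,4S,5S,9R,10S,13R,14R)-13,14-epoxy-3,15-dihydroxylabd-8(17)-en-19-oate (equatorial 3-OH) | C=C1CC[C@H]2[C@@](C)(CC[C@@H](O)[C@@]2(C)C(=O)OC)[C@@H]1CC[C@@]1(C)O[C@@H]1CO
F6 | step 8 | methyl (3R,4R,5R,9S,10R,13R,14R)-3α,15-diacetoxy-13,14-epoxylabd-8(17)-en-19-oate | C=C1CC[C@@H]2[C@](C)(CC[C@@H](OC(C)=O)[C@]2(C)C(=O)OC)[C@H]1CC[C@@]1(C)O[C@@H]1COC(C)=O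
F7 | step 8 | methyl (3R,4R,5R,9S,10R,13R,14R)-3α-acetoxy-13,14-epoxy-15-hydroxylabd-8(17)-en-19-oate | C=C1CC[C@@H]2[C@](C)(CC[C@@H](OC(C)=O)[C@]2(C)C(=O)OC)[C@H]1CC[C@@]1(C)O[C@@H]1CO
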